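**Plan**

- Retrosynthesis: the tert-butyl ester of the dienoic acid is cut first, then ring bond C3–C4 (intramolecular Claisen), then the C2–O1 ester bond and the C2–C3 bond of the beta-keto ester (acylketene from the chain acid and Meldrum's acid), then the single bond between the two alkenes of the diene (Suzuki–Miyaura), and last the trisubstituted C=C (Wittig) and the alkyne carbon (aldehyde homologation).
- Enabling feature: in the only ring (O1, C2 lactone carbonyl, C3, C4 enol carbon, C5H2, C6 bearing CH3) C3 is bonded to C2, C4 and the side-chain ketone. Ketone–C3–C2(=O)–O1 is therefore a beta-keto ester and O1–C6–C5–C4 an (R)-3-hydroxybutanoate, so joining C3 to C4 is a Dieckmann-type ester condensation.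
- Forward: the open chain is finished first (bromo-enoate + alkenylboronate to the diene, isopropylidene to the acid, acid to acyl Meldrum's acid to the beta-keto ester of the hydroxy ester). The single ring is closed in the penultimate step and the tert-butyl ester is removed last.
- Stereochemistry: all three stereocenters are bought, from (S)-2-methylbutan-1-ol, (R)-citronellal and methyl (R)-3-hydroxybutanoate. The trisubstituted alkene geometry comes from a Z-selective bromo-ylide Wittig reaction followed by a stereoretentive coupling, the disubstituted E alkene from syn hydroboration of a terminal alkyne.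

Key step: step 10

Remark: the acyl-dihydropyranone is drawn throughout as the 4-hydroxy enol tautomer of the target SMILES; it will equilibrate with its other enol forms, which affects no step.

**Route**

Step 1
Reactants: 1 tert-butyl 2-(triphenyl-λ5-phosphanylidene)acetate
Product: 3 tert-butyl 2-bromo-2-(triphenyl-λ5-phosphanylidene)acetate, via bromophosphonium bromide 2 (not isolated)
Conditions: Br2 (1.0 equiv), CH2Cl2, −78 °C; then aq. NaOH, 0 °C
Reagents that add atoms: bromine, BrBr
Why: Electrophilic bromination of the stabilised ylide at carbon gives the alpha-bromophosphonium salt, whose remaining acidic C–H is removed by hydroxide to give the brominated stabilised ylide (halogenation–deprotonation of a phosphorane).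

Step 2
Reactants: 4 (S)-2-methylbutan-1-ol; 3 tert-butyl 2-bromo-2-(triphenyl-λ5-phosphanylidene)acetate
Product: 6 tert-butyl (2Z,4S)-2-bromo-4-methylhex-2-enoate, via (S)-2-methylbutanal 5 (not isolated)
Conditions: TEMPO (2,2,6,6-tetramethylpiperidin-1-oxyl, 1 mol%), KBr (10 mol%), aq. NaOCl/NaHCO3 (pH 9.5), CH2Cl2, 0 °C; organic phase washed and dried, then 3, CH2Cl2, 0 °C → rt
Reagents that add atoms: none
Why: Nitroxyl-catalysed hypochlorite oxidation gives the configurationally labile alpha-branched aldehyde without amine base, and the immediate Wittig reaction with the stabilised bromo ylide should place the alkyl group trans to the ester (Z because Br outranks the ester carbon), as is usual for alpha-halo stabilised ylides; the stereocenter is the one bought with 4.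

Step 3
Reactants: 7 (R)-citronellal [(3R)-3,7-dimethyloct-6-enal]
Product: 8 (4R)-4,8-dimethylnon-7-en-1-yne
Conditions: dimethyl (1-diazo-2-oxopropyl)phosphonate, K2CO3, MeOH, 0 °C → rt
Reagents that add atoms: dimethyl (1-diazo-2-oxopropyl)phosphonate, CC(=O)C(=[N+]=[N-])P(=O)(OC)OC
Why: Ohira–Bestmann (Seyferth–Gilbert) homologation turns the aldehyde into the terminal alkyne with one added carbon, and the stereocenter, beta to the carbonyl, cannot be enolised under carbonate/methanol.

Step 4
Reactants: 8 (4R)-4,8-dimethylnon-7-en-1-yne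
Product: 9 2-[(1E,4R)-4,8-dimethylnona-1,7-dien-1-yl]-4,4,5,5-tetramethyl-1,3,2-dioxaborolane
Conditions: pinacolborane (1.2 equiv), Cp2Zr(H)Cl (10 mol%), Et3N (10 mol%), neat, 60 °C
Reagents that add atoms: pinacolborane, CC1(C)OBOC1(C)C
Why: Zirconocene hydride-catalysed hydroboration of a terminal alkyne is a syn, anti-Markovnikov addition that should give only the (E)-1-alkenylboronate, while pinacolborane leaves the trisubstituted alkene alone.

Step 5
Reactants: 9 2-[(1E,4R)-4,8-dimethylnona-1,7-dien-1-yl]-4,4,5,5-tetramethyl-1,3,2-dioxaborolane; 6 tert-butyl (2Z,4S)-2-bromo-4-methylhex-2-enoate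
Product: 10 tert-butyl (2E,3E,6R)-6,10-dimethyl-2-[(2S)-2-methylbutylidene]undeca-3,9-dienoate
Conditions: Pd(PPh3)4 (5 mol%), K3PO4, 1,4-dioxane/H2O, 60 °C
Reagents that add atoms: none
Why: Suzuki–Miyaura coupling of an alkenyl bromide with an alkenylboronate proceeds with retention at both sp2 carbons, so the Z bromide and the E boronate fix both diene geometries, and the tert-butyl ester is inert to aqueous phosphate.

Step 6
Reactants: 10 tert-butyl (2E,3E,6R)-6,10-dimethyl-2-[(2S)-2-methylbutylidene]undeca-3,9-dienoate
Product: 12 tert-butyl (2E,3E,6R)-6-methyl-2-[(2S)-2-methylbutylidene]-9-oxonon-3-enoate, via terminal epoxide 11 (not isolated)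
Conditions: 3-chloroperoxybenzoic acid (mCPBA, 1.0 equiv), CH2Cl2, −20 °C; crude epoxide, H5IO6, THF/Et2O, 0 °C
Reagents that add atoms: 3-chloroperoxybenzoic acid, OOC(=O)c1cccc(Cl)c1
Why: Prilezhaev epoxidation should be fastest at the isolated, electron-rich trisubstituted alkene because the ester-bearing diene is deactivated, and periodic acid then opens the epoxide and cleaves the glycol to the aldehyde and acetone.

Step 7
Reactants: 12 tert-butyl (2E,3E,6R)-6-methyl-2-[(2S)-2-methylbutylidene]-9-oxonon-3-enoate
Product: 13 (4R,6E,8E,10S)-8-(tert-butoxycarbonyl)-4,10-dimethyldodeca-6,8-dienoic acid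
Conditions: NaClO2, NaH2PO4, 2-methylbut-2-ene, tBuOH/H2O, rt
Reagents that add atoms: sodium chlorite, [Na+].[O-]Cl=O
Why: Pinnick oxidation converts the aldehyde into the acid at buffered mild pH, and the alkene scavenger removes hypochlorous acid before it can add to the diene.

Step 8
Reactants: 13 (4R,6E,8E,10S)-8-(tert-butoxycarbonyl)-4,10-dimethyldodeca-6,8-dienoic acid; 14 Meldrum's acid (2,2-dimethyl-1,3-dioxane-4,6-dione)
Product: 15 tert-butyl (2E,3E,6R)-9-(2,2-dimethyl-4,6-dioxo-1,3-dioxan-5-ylidene)-9-hydroxy-6-methyl-2-[(2S)-2-methylbutylidene]non-3-enoate (the 5-acyl Meldrum's acid of 13, enol form)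
Conditions: N,N'-dicyclohexylcarbodiimide (1.1 equiv), 4-(dimethylamino)pyridine (1.5 equiv), CH2Cl2, 0 °C → rt; filtration, aq. KHSO4 wash
Reagents that add atoms: none
Why: Carbodiimide/DMAP activation of the acid and C-acylation of the highly acidic Meldrum's acid (Steglich-type coupling) is the standard entry to acyl Meldrum's acids and touches neither the diene nor the tert-butyl ester.

Step 9
Reactants: 15 the 5-acyl Meldrum's acid of 13; 16 methyl (R)-3-hydroxybutanoate
Product: 18 1-tert-butyl 11-[(2R)-4-methoxy-4-oxobutan-2-yl] (2E,3E,6R)-6-methyl-2-[(2S)-2-methylbutylidene]-9-oxoundec-3-enedioate, via acylketene 17 (not isolated)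
Conditions: 16 (1.5 equiv), toluene, 80 °C
Reagents that add atoms: none
Why: Thermolysis of an acyl Meldrum's acid expels acetone and CO2 to give an acylketene that the secondary alcohol traps as the beta-keto ester under neutral conditions, so the elimination-prone beta-acyloxy ester is formed without base and the C–O bond of the carbinol stereocenter is untouched.

Step 10
Reactants: 18 the beta-keto ester of methyl (R)-3-hydroxybutanoate described in step 9
Product: 19 tert-butyl (2E,3E,6R)-9-[(6R)-4-hydroxy-6-methyl-2-oxo-5,6-dihydro-2H-pyran-3-yl]-6-methyl-2-[(2S)-2-methylbutylidene]-9-oxonon-3-enoate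
Conditions: KOtBu (1.1 equiv), tBuOH/THF, 0 °C → rt; then 1 M HCl
Reagents that add atoms: none
Why: KOtBu removes a proton only from C3, the CH2 between the chain ketone and the C2 ester carbonyl, and this stabilised enolate adds to the methyl ester carbonyl (the future C4); the tetrahedral intermediate expels methoxide, which at once deprotonates the new, strongly acidic tricarbonyl unit and makes the C-acylation irreversible. This is a Lacey–Dieckmann cyclisation (intramolecular Claisen condensation of a beta-keto ester of a hydroxy ester), the six-membered counterpart of the 3-acyltetronic acid synthesis and of the base-induced closure of 3-acyloxyalkanoates to 4-hydroxy-5,6-dihydropyran-2-ones. The ring O1–C2–C3–C4–C5–C6 closes in the 6-exo-trig mode by forming the C3–C4 bond. No stereocenter is created: C6 keeps the R configuration of 16 because its C–O bond is never broken, and the two chain stereocenters are remote from every site that is deprotonated. The step needs C-acylation to win over beta-elimination of the acyloxy group and over attack on the dienoate; this is secured because the single equivalent of hindered base is consumed by the doubly activated C3–H, the resulting enolate makes the acyloxy group a poor leaving group (it would have to leave as a dianion) and leaves C5–H untouched, and the tert-butyl dienoate is too hindered to serve as acceptor.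

Step 11
Reactants: 19 the tert-butyl ester named in step 10
Product: 20 (2E,3E,6R)-9-[(6R)-4-hydroxy-6-methyl-2-oxo-5,6-dihydro-2H-pyran-3-yl]-6-methyl-2-[(2S)-2-methylbutylidene]-9-oxonon-3-enoic acid (target)
Conditions: CF3CO2H/CH2Cl2, 0 °C → rt
Reagents that add atoms: none
Why: Acidolysis of the tert-butyl ester (loss of 2-methylpropene through the tert-butyl cation) frees the dienoic acid without base, so the lactone, the tricarbonyl unit and the diene geometry should be preserved.

**Compound list**

1 | tert-butyl 2-(triphenyl-λ5-phosphanylidene)acetate | CC(C)(C)OC(=O)C=P(c1ccccc1)(c1ccccc1)c1ccccc1 | starting material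
2 | (1-bromo-2-tert-butoxy-2-oxoethyl)triphenylphosphonium bromide (formed in the flask) | CC(C)(C)OC(=O)C(Br)[P+](c1ccccc1)(c1ccccc1)c1ccccc1.[Br-] | intermediate
3 | tert-butyl 2-bromo-2-(triphenyl-λ5-phosphanylidene)acetate | CC(C)(C)OC(=O)C(Br)=P(c1ccccc1)(c1ccccc1)c1ccccc1 | intermediate
4 | (S)-2-methylbutan-1-ol | CC[C@H](C)CO | starting material
5 | (S)-2-methylbutanal (kept in solution) | CC[C@H](C)C=O | intermediate
6 | tert-butyl (2Z,4S)-2-bromo-4-methylhex-2-enoate (Br cis to the sec-butyl group) | CC[C@H](C)/C=C(\Br)C(=O)OC(C)(C)C | intermediate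
7 | (R)-citronellal, (3R)-3,7-dimethyloct-6-enal | C[C@H](CCC=C(C)C)CC=O | starting material
8 | (4R)-4,8-dimethylnon-7-en-1-yne | C[C@H](CCC=C(C)C)CC#C | intermediate
9 | 2-[(1E,4R)-4,8-dimethylnona-1,7-dien-1-yl]-4,4,5,5-tetramethyl-1,3,2-dioxaborolane | C[C@H](CCC=C(C)C)C/C=C/B1OC(C)(C)C(C)(C)O1 | intermediate
10 | tert-butyl (2E,3E,6R)-6,10-dimethyl-2-[(2S)-2-methylbutylidene]undeca-3,9-dienoate (sec-butyl trans to the ester) | CC[C@H](C)/C=C(\C=C\C[C@H](C)CCC=C(C)C)C(=O)OC(C)(C)C | intermediate
11 | tert-butyl (2E,3E,6R)-8-(3,3-dimethyloxiran-2-yl)-6-methyl-2-[(2S)-2-methylbutylidene]oct-3-enoate (both epimers at the oxirane CH, formed in the flask) | CC[C@H](C)/C=C(\C=C\C[C@H](C)CCC1OC1(C)C)C(=O)OC(C)(C)C | intermediate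
12 | tert-butyl (2E,3E,6R)-6-methyl-2-[(2S)-2-methylbutylidene]-9-oxonon-3-enoate | CC[C@H](C)/C=C(\C=C\C[C@H](C)CCC=O)C(=O)OC(C)(C)C | intermediate
13 | (4R,6E,8E,10S)-8-(tert-butoxycarbonyl)-4,10-dimethyldodeca-6,8-dienoic acid | CC[C@H](C)/C=C(\C=C\C[C@H](C)CCC(=O)O)C(=O)OC(C)(C)C | intermediate
14 | Meldrum's acid, 2,2-dimethyl-1,3-dioxane-4,6-dione | CC1(C)OC(=O)CC(=O)O1 | starting material
15 | tert-butyl (2E,3E,6R)-9-(2,2-dimethyl-4,6-dioxo-1,3-dioxan-5-ylidene)-9-hydroxy-6-methyl-2-[(2S)-2-methylbutylidene]non-3-enoate | CC[C@H](C)/C=C(\C=C\C[C@H](C)CCC(O)=C1C(=O)OC(C)(C)OC1=O)C(=O)OC(C)(C)C | intermediate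
16 | methyl (R)-3-hydroxybutanoate | C[C@@H](O)CC(=O)OC | starting material
17 | tert-butyl (2E,3E,6R)-6-methyl-2-[(2S)-2-methylbutylidene]-9,11-dioxoundeca-3,10-dienoate (acylketene, formed in the flask) | CC[C@H](C)/C=C(\C=C\C[C@H](C)CCC(=O)C=C=O)C(=O)OC(C)(C)C | intermediate
18 | 1-tert-butyl 11-[(2R)-4-methoxy-4-oxobutan-2-yl] (2E,3E,6R)-6-methyl-2-[(2S)-2-methylbutylidene]-9-oxoundec-3-enedioate | CC[C@H](C)/C=C(\C=C\C[C@H](C)CCC(=O)CC(=O)O[C@H](C)CC(=O)OC)C(=O)OC(C)(C)C | intermediate
19 | tert-butyl (2E,3E,6R)-9-[(6R)-4-hydroxy-6-methyl-2-oxo-5,6-dihydro-2H-pyran-3-yl]-6-methyl-2-[(2S)-2-methylbutylidene]-9-oxonon-3-enoate | CC[C@H](C)/C=C(\C=C\C[C@H](C)CCC(=O)C1=C(O)C[C@@H](C)OC1=O)C(=O)OC(C)(C)C | intermediate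
20 | (2E,3E,6R)-9-[(6R)-4-hydroxy-6-methyl-2-oxo-5,6-dihydro-2H-pyran-3-yl]-6-methyl-2-[(2S)-2-methylbutylidene]-9-oxonon-3-enoic acid | CC[C@H](C)/C=C(\C=C\C[C@H](C)CCC(=O)C1=C(O)C[C@@H](C)OC1=O)C(=O)O | target

**Count**

Total steps: 11. Longest linear sequence: 9 steps (7 to 20 through steps 3–11; the branch from 1 through steps 1, 2 and 5–11 is equally long).

**Steps most likely to fail, with fallbacks**

Step 10. The enolate acylation may be slower than expected for the six-membered ring, and on warming the ester linkage may be lost by beta-elimination of the acyloxy group (E1cB) before the ring closes. The fallback makes the ring first and attaches the chain acyl group afterwards. It sets out from 16 and acid 13. Hydroxy ester 16 is treated with excess LiCH2CO2tBu (from tert-butyl acetate and LiN(iPr)2, THF, −78 to −20 °C) in a crossed Claisen condensation to give tert-butyl (R)-5-hydroxy-3-oxohexanoate F1. CF3CO2H in CH2Cl2 removes the tert-butyl group and the delta-hydroxy beta-keto acid lactonises to (R)-4-hydroxy-6-methyl-5,6-dihydro-2H-pyran-2-one F2. N,N'-Dicyclohexylcarbodiimide with catalytic DMAP joins 13 and F2 as the 4-O-acyl enol ester of 13 with the dihydropyranone F3. A full equivalent of DMAP in warm toluene should then move the acyl group from O4 to C3 (Fries-type 1,3 O-to-C acyl shift), which returns to the route at 19.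

Step 6. The peracid may also attack the disubstituted alkene of the diene, or a second equivalent may react, so that chemoselectivity for the isopropylidene group is incomplete. The fallback cleaves this alkene before the diene exists and sets out from 8. Ozonolysis at −78 °C in CH2Cl2, stopped at the first excess of ozone and worked up with Me2S, should cleave the trisubstituted alkene far faster than the alkyne and give (R)-4-methylhept-6-ynal F4. HC(OMe)3 with catalytic TsOH in MeOH protects it as (4R)-7,7-dimethoxy-4-methylhept-1-yne F5. Hydroboration as in step 4 gives 2-[(1E,4R)-7,7-dimethoxy-4-methylhept-1-en-1-yl]-4,4,5,5-tetramethyl-1,3,2-dioxaborolane F6. Coupling with 6 as in step 5 gives tert-butyl (2E,3E,6R)-9,9-dimethoxy-6-methyl-2-[(2S)-2-methylbutylidene]non-3-enoate F7. Dilute aqueous HCl in THF hydrolyses the acetal without cleaving the tert-butyl ester and returns to the route at 12.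

Step 2. The bromo ylide is a weak nucleophile, so olefination may be slow enough for the alpha-branched aldehyde to enolise (erosion of enantiopurity), and the Z selectivity may be incomplete. The fallback sets out from 4 and the parent ylide 1. Alcohol 4 is oxidised as before to 5, and the faster, E-selective Wittig reaction with 1 gives tert-butyl (2E,4S)-4-methylhex-2-enoate F8. Br2 in CH2Cl2 at 0 °C adds to give tert-butyl (4S)-2,3-dibromo-4-methylhexanoate F9. Et3N then removes HBr from C2/C3 to give the thermodynamically preferred Z bromo-enoate, which returns to the route at 6.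

**Further compounds**

F1 | step 10 | tert-butyl (R)-5-hydroxy-3-oxohexanoate | C[C@@H](O)CC(=O)CC(=O)OC(C)(C)C
F2 | step 10 | (R)-4-hydroxy-6-methyl-5,6-dihydro-2H-pyran-2-one | C[C@@H]1CC(O)=CC(=O)O1
F3 | step 10 | (2R)-2-methyl-6-oxo-3,6-dihydro-2H-pyran-4-yl ester of acid 13 (4-O-acyl enol ester) | CC[C@H](C)/C=C(\C=C\C[C@H](C)CCC(=O)OC1=CC(=O)O[C@H](C)C1)C(=O)OC(C)(C)C
F4 | step 6 | (R)-4-methylhept-6-ynal | C[C@H](CCC=O)CC#C
F5 | step 6 | (4R)-7,7-dimethoxy-4-methylhept-1-yne | C[C@H](CCC(OC)OC)CC#C
F6 | step 6 | 2-[(1E,4R)-7,7-dimethoxy-4-methylhept-1-en-1-yl]-4,4,5,5-tetramethyl-1,3,2-dioxaborolane | C[C@H](CCC(OC)OC)C/C=C/B1OC(C)(C)C(C)(C)O1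
F7 | step 6 | tert-butyl (2E,3E,6R)-9,9-dimethoxy-6-methyl-2-[(2S)-2-methylbutylidene]non-3-enoate | CC[C@H](C)/C=C(\C=C\C[C@H](C)CCC(OC)OC)C(=O)OC(C)(C)C
F8 | step 2 | tert-butyl (2E,4S)-4-methylhex-2-enoate | CC[C@H](C)/C=C/C(=O)OC(C)(C)C
F9 | step 2 | tert-butyl (4S)-2,3-dibromo-4-methylhexanoate (anti adducts) | CC[C@H](C)C(Br)C(Br)C(=O)OC(C)(C)C
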